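All runs were generated by integration from invented constants.

Divide the final target of a flask by what else became of its substrate, then by the equivalents of partner. I applied this to the two earlier flasks, which look nearly the same and differ in partner and temperature.

| setting | south | north | summer | winter |
|---|---|---|---|---|
| substrate | 20 mM | 20 mM | 20 mM | 20 mM |
| partner | 1.5 equiv | 3.3 equiv | 2.00 equiv | 4.00 equiv |
| capture agent | 6 mM | 6 mM | 6.00 mM | 6.00 mM |
| temperature | 35 °C | 46 °C | 50 °C | 30 °C |
| remark | run made earlier | run made earlier |  |  |
| time |  |  | 12 min | 6.0 min |

- south (time / min: target / %, substrate / %): 2.00: 7.6, 30.3; 3.00: 11.8, 17.4; 5.00: 13.4, 5.8; 6.00: 13.6, 3.5; 8.00: 14.8, 1.1; 10.0: 13.5, 0.3; 12.0: 13.6, 0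
- north (time / min: target / %, substrate / %): 0.500: 10.1, 36.0; 0.667: 11.7, 26.3; 1.00: 15.5, 13.7; 1.50: 16.5, 5.3; 2.50: 17.1, 1.1; 4.00: 18.2, 1.4; 6.00: 17.8, 0

(readings scatter by 0.5 percentage points)

- the flask that ends with the higher amount of target, in percent of the substrate charged, or "neither" when 2 percentage points or less lies between them (summer / winter / neither)
- final target, as a percentage of the substrate charged, in summer
- final target, as a percentage of the substrate charged, in winter

- a reading or a percentage of target counts all its forms, free or not
- a reading of substrate is of its free form alone

The north run ended higher than the south run, at 17.8 % of target against 13.6 %, yet it held 2.20 times the partner. The quotient above, a selectivity factor σ = 0.105 in south, read 0.0656 in north. So, if the target path scales with partner at a fixed 20 mM of substrate, partner raised the target while heat took part of that back, lowering σ 1.60-fold between 35 °C and 46 °C.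

I carried that factor geometrically along temperature, which gave σ = 0.130 for winter and 0.0553 for summer. With ρ = σ × equivalents, the final share is ρ/(ρ + 1). Summer runs hotter than north, so I took its conversion as complete and reckoned 9.96 %. Winter at full conversion gives 34.2 %.

For winter's clock, the first-order decay constant of substrate read 0.551 min⁻¹ in south and 1.92 min⁻¹ in north. Dividing each by ρ + 1 isolates the side path, and scaling that to winter gives a total of 0.420 min⁻¹. My winter figure was therefore 31.4 %, and I chose winter.

The forecast also chose winter, with 12 % for summer and 22 % for winter, on the ground that “heat must favour the waste path”. Its winter number is what one gets from the last north reading scaled with the partner charged, 21.6 %; mine lay higher.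

The simulation gave winter: 9.48 % in summer and 33.8 % in winter.

    substrate + partner → open intermediate (k = 0.120 M⁻¹ s⁻¹, Ea = 45.0 kJ mol⁻¹)
    partner + open intermediate → target (k = 3.80 M⁻¹ s⁻¹, Ea = 62.0 kJ mol⁻¹)
    substrate → side product (k = 0.0420 s⁻¹, Ea = 89.0 kJ mol⁻¹)
    capture agent + open intermediate → trapped intermediate (k = 0.190 M⁻¹ s⁻¹, Ea = 60.0 kJ mol⁻¹)
    partner → decomposed reagent (k = 0.00160 s⁻¹, Ea = 88.0 kJ mol⁻¹)
    substrate + target ⇌ idle adduct, settled at all times (K = 12.0 M⁻¹, ΔH = −31.0 kJ mol⁻¹)
    (constants at 50 °C)

The main reason for summer's low end was the passing of substrate into side product: with that step taken away, summer ended at 59.0 % instead of 9.48 %. In winter, target over side product per equivalent at 60.0 min comes to σ = 0.148, against my 0.130. The neighbour flask, winter with 1.60 equiv of partner, still holds 13 % of its substrate unbound at its end, so my winter σ gives 15.0 %, and that flask ended at 15.7 %.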